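The target's three bromines sit on three of the four carbons ortho to the phenol oxygens. Each ring is numbered from its C–OH carbon, and the CH2 bridge joins C4 of ring A to C4′ of ring B. The bromines are at C2 of ring A and at C2′/C6′ of ring B. Since the bridge blocks both para carbons, the ortho carbons are the only activated sites. All three C–Br bonds are therefore disconnected together, provided the fourth ortho carbon, C6 of ring A, is masked. The precursor is bisphenol F carrying one tert-butyl group at C6. Bromination to saturation then installs exactly three bromines in one operation, and acid-mediated transfer of the tert-butyl group to toluene uncovers C6–H.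

Key step: step 2

Remark on the chemistry: the target has no stereocentre, stereogenic axis or configured double bond, so it is a single achiral compound and no stereocontrol is required. The precursor and product structures of the key step were checked and need no correction.

**Step 1**
Reactants: 1 4,4′-methylenediphenol (bisphenol F); 2 tert-butanol
Product: 3 2-tert-butyl-4-(4-hydroxybenzyl)phenol (one tert-butyl group ortho to the hydroxyl of ring A, i.e. on C6 in the numbering used above; ring B unsubstituted)
Conditions: 2 (0.6 equiv, slow addition), 85% H3PO4, toluene, 85 °C; chromatography, recovered 1 recycled
Reagents that add atoms: none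
Why: Friedel–Crafts alkylation in which the tert-butyl cation from 2 attacks a phenol ring ortho to oxygen because the para carbon carries the bridge, any aryl tert-butyl ether reverts under the acid, and keeping 2 limiting should hold dialkylation down so that 3 can be separated from the more polar 1 and the less polar bis-alkylated material.

**Step 2**
Reactants: 3 2-tert-butyl-4-(4-hydroxybenzyl)phenol
Product: 4 2-bromo-6-tert-butyl-4-(3,5-dibromo-4-hydroxybenzyl)phenol
Conditions: Br2 (3.0 equiv), NaOAc (3.3 equiv), AcOH–CH2Cl2, 0 °C to rt, dark; aq. NaHSO3
Reagents that add atoms: bromine, BrBr
Why: Each phenol ring attacks bromine at an open ortho carbon (electrophilic aromatic substitution through an ortho-bromo cyclohexadienone/arenium species that tautomerises back to the phenol), and acetate takes up each equivalent of HBr. The closest known reaction type is the exhaustive ortho-bromination of para-substituted phenols, as in the 2,6-dibromination of 4-alkylphenols and the monobromination of 2-tert-butyl-4-alkylphenols. No ring is closed and no stereocentre is formed. The step needs site- and chemoselectivity: only C2 of ring A and C2′/C6′ of ring B may react, not the tert-butyl-bearing C6 (ipso substitution), the bridge carbons C4/C4′ (ipso attack with C–C scission) or the benzylic CH2. The substrate secures this because the bridge occupies both para carbons and the tert-butyl group occupies and shields C6, so the three remaining ortho C–H carbons are the only activated, unhindered positions and the number of bromines is set by the number of open sites. Exactly three equivalents of bromine, acetate buffering, low temperature and exclusion of light should keep the reaction ionic and stop it at 4.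

**Step 3**
Reactants: 4 2-bromo-6-tert-butyl-4-(3,5-dibromo-4-hydroxybenzyl)phenol
Product: 5 2,6-dibromo-4-(3-bromo-4-hydroxybenzyl)phenol (target)
Conditions: AlCl3 (2.5 equiv), MeNO2, toluene, 25–50 °C; then ice/aq. HCl
Reagents that add atoms: none
Why: Retro-Friedel–Crafts transalkylation (trans-tert-butylation) in which ipso protonation at C6 of ring A, assisted by the ortho hydroxyl, releases the tert-butyl cation that toluene traps irreversibly, while the nitromethane-moderated aluminium chloride should be mild enough to leave the diarylmethane bridge and the three C–Br bonds in place.

**Compound list**
1 | 4,4′-methylenediphenol (bisphenol F) | Oc1ccc(Cc2ccc(O)cc2)cc1 | starting material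
2 | tert-butanol | CC(C)(C)O | starting material
3 | 2-tert-butyl-4-(4-hydroxybenzyl)phenol | CC(C)(C)c1cc(Cc2ccc(O)cc2)ccc1O | intermediate
4 | 2-bromo-6-tert-butyl-4-(3,5-dibromo-4-hydroxybenzyl)phenol | CC(C)(C)c1cc(Cc2cc(Br)c(O)c(Br)c2)cc(Br)c1O | intermediate
5 | 2,6-dibromo-4-(3-bromo-4-hydroxybenzyl)phenol (achiral) | Oc1ccc(Cc2cc(Br)c(O)c(Br)c2)cc1Br | target

Total step count: 3
Longest linear sequence: 3 steps (1 → 3 → 4 → 5)

**Steps most likely to fail**

Step 2 (key step). The bromination may not stop cleanly at the three open ortho carbons. Possible failures are ipso substitution at the tert-butyl-bearing carbon, ipso attack at the bridge carbons with C–C scission, radical substitution at the benzylic CH2, or uneven bromination that leaves under-brominated material. The fallback gives up the blocking group and sets out from 1. Bromination of 1 to saturation (Br2 in slight excess over four equivalents, NaOAc, AcOH) should give 4,4′-methylenebis(2,6-dibromophenol) F1, in which all four bromines are equivalent. Removal of any one of them leads to a single product. This would be done by double deprotonation (NaH, THF), bromine–lithium exchange with one equivalent of n-BuLi at −78 °C and protonation with methanol. The monodebrominated product is separated from unreacted F1 (recycled) and from doubly debrominated material. The fallback comes back to the route at 5.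

Step 3. The Lewis acid may mobilise more than the tert-butyl group. Possible failures are transfer of bromine to toluene or to the freed C6 position (hydrodebromination or bromine scrambling) and transbenzylation at the CH2 bridge. The fallback avoids any acid-labile blocking group and sets out from 1.
- Statistical mono-acetylation (Ac2O 0.5 equiv, pyridine, CH2Cl2, 0 °C; diol and diacetate recycled) should give 4-(4-hydroxybenzyl)phenyl acetate F2, whose acetylated ring is deactivated.
- Bromination with two equivalents of Br2 (NaOAc, AcOH) should then dibrominate only the free phenol ring to give 4-(3,5-dibromo-4-hydroxybenzyl)phenyl acetate F3.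
- Saponification (LiOH, THF–H2O, then dilute acid) should give 2,6-dibromo-4-(4-hydroxybenzyl)phenol F4.
- One equivalent of Br2 (CH2Cl2, −20 °C) should monobrominate the only ring that still has open ortho carbons, the first bromine slowing a second substitution.

The fallback comes back to the route at 5.

Step 1. Desymmetrisation by C-alkylation is statistical. The alkylation may not be held at the mono stage, and 3 may prove hard to separate from 1 and from bis-alkylated material. The fallback moves the statistical event to oxygen, where the components differ strongly in polarity, and sets out from 1.
- Mono-pivaloylation (PivCl 0.5 equiv, Et3N, CH2Cl2, 0 °C; diol and diester recycled) should give 4-(4-hydroxybenzyl)phenyl pivalate F5.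
- Friedel–Crafts tert-butylation with 2 (slight excess, H3PO4, toluene, 85 °C) should take place only on the free phenol ring, the ester ring being deactivated, and give 4-(3-tert-butyl-4-hydroxybenzyl)phenyl pivalate F6.
- Ester hydrolysis (NaOH, THF–H2O, 50 °C, then dilute acid) comes back to the route at 3.

**Further compounds**
F1 | step 2 | 4,4′-methylenebis(2,6-dibromophenol) | Oc1c(Br)cc(Cc2cc(Br)c(O)c(Br)c2)cc1Br
F2 | step 3 | 4-(4-hydroxybenzyl)phenyl acetate | CC(=O)Oc1ccc(Cc2ccc(O)cc2)cc1
F3 | step 3 | 4-(3,5-dibromo-4-hydroxybenzyl)phenyl acetate | CC(=O)Oc1ccc(Cc2cc(Br)c(O)c(Br)c2)cc1
F4 | step 3 | 2,6-dibromo-4-(4-hydroxybenzyl)phenol | Oc1ccc(Cc2cc(Br)c(O)c(Br)c2)cc1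
F5 | step 1 | 4-(4-hydroxybenzyl)phenyl pivalate | CC(C)(C)C(=O)Oc1ccc(Cc2ccc(O)cc2)cc1
F6 | step 1 | 4-(3-tert-butyl-4-hydroxybenzyl)phenyl pivalate | CC(C)(C)C(=O)Oc1ccc(Cc2ccc(O)c(c2)C(C)(C)C)cc1
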